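**Retrosynthetic overview**
- The target is released in one reductive operation from a tetra-O-benzyl diarylcarbinol that still carries a 1,3-dithiane in the ring A–ring B tether.
- Key disconnection (ring A CH2–CH2 ring B bond): a 2-lithio-2-aryl-1,3-dithiane, the masked acyl anion of the ring-B aldehyde, is alkylated by the ring-A benzyl chloride. The same flask then continues with ortho-lithiation between the two ring-B oxygens and addition to the ring C–D aldehyde, whose formyl carbon becomes the methylene bridge.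
- The ring C–D aldehyde comes from lateral (benzylic) alkylation of the tert-butyl imine of 4-benzyloxy-2-methoxy-6-methylbenzaldehyde with 3-benzyloxybenzyl bromide. The ring-C oxygen pattern is fixed by hydrogen-bond-differentiated alkylation of orcylaldehyde.
- Rings: all four benzene rings are bought intact (A: O-benzylvanillyl chloride; B: 3-hydroxy-5-methoxybenzaldehyde; C: orcylaldehyde; D: 3-benzyloxybenzyl bromide). The only ring formed is the auxiliary 1,3-dithiane (step 2), which is destroyed in the last step.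

Assumption: the target has no stereocentre (it is achiral), so no enantiocontrol is needed; the one carbinol stereocentre of intermediate 16 is racemic and is erased in step 6.

**Route**

Step 1
Reactants: 1 3-hydroxy-5-methoxybenzaldehyde
Product: 2 3-(benzyloxy)-5-methoxybenzaldehyde
Conditions: BnBr (1.1 equiv), K2CO3, DMF, 50 °C
Reagents that add atoms: benzyl bromide BrCc1ccccc1
Why: Williamson etherification of the single phenol (phenoxide SN2 on BnBr) installs a benzyl ether that later directs ortho-lithiation and is removed by hydrogenolysis; no stereocentre is involved.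

Step 2
Reactants: 2 3-(benzyloxy)-5-methoxybenzaldehyde
Product: 3 2-[3-(benzyloxy)-5-methoxyphenyl]-1,3-dithiane
Conditions: HS(CH2)3SH (1.1 equiv), BF3·OEt2 (cat.), CH2Cl2, 0 °C → rt
Reagents that add atoms: propane-1,3-dithiol SCCCS
Why: Lewis-acid-catalysed dithioacetalisation converts the aryl aldehyde into its 1,3-dithiane (Corey–Seebach acyl-anion precursor, C2–H pKa about 31) without affecting the aryl ethers; no stereocentre is formed.

Step 3
Reactants: 4 2,4-dihydroxy-6-methylbenzaldehyde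
Product: 6 4-(benzyloxy)-2-methoxy-6-methylbenzaldehyde, via mono-benzyl ether 5 (not isolated)
Conditions: BnBr (1.05 equiv), KHCO3, MeCN, 60 °C; then K2CO3, MeI, 60 °C
Reagents that add atoms: benzyl bromide BrCc1ccccc1; iodomethane CI
Why: Regioselective Williamson alkylation controlled by the intramolecular O–H···O=C hydrogen bond: with weak base only the free, more acidic 4-OH is benzylated, after which the stronger base and MeI methylate the chelated 2-OH in the same flask, fixing the ring-C oxygen pattern without isomers; no stereocentre.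

Step 4
Reactants: 6 4-(benzyloxy)-2-methoxy-6-methylbenzaldehyde; 7 1-(benzyloxy)-3-(bromomethyl)benzene
Product: 11 4-(benzyloxy)-2-{2-[3-(benzyloxy)phenyl]ethyl}-6-methoxybenzaldehyde, via tert-butyl imine 8 (not isolated), via lithiated imine 9 (not isolated), via alkylated imine 10 (not isolated)
Conditions: t-BuNH2, 4 Å MS, CH2Cl2, rt, evaporate; LDA (1.2 equiv), THF, −78 → −30 °C; 7, −78 °C → rt; 1 M HCl, THF, rt
Reagents that add atoms: none
Why: Imine-directed lateral (benzylic) lithiation–alkylation: the tert-butyl imine masks the aldehyde against addition and acidifies the ortho-methyl group, LDA gives the aza-o-xylylene anion 9, which is benzylated by bromide 7 in an SN2 reaction, and acid hydrolysis returns the aldehyde; no stereocentre is formed.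

Step 5
Reactants: 3 2-[3-(benzyloxy)-5-methoxyphenyl]-1,3-dithiane; 12 1-(benzyloxy)-4-(chloromethyl)-2-methoxybenzene; 11 4-(benzyloxy)-2-{2-[3-(benzyloxy)phenyl]ethyl}-6-methoxybenzaldehyde
Product: 16 [2-(benzyloxy)-4-{2-[4-(benzyloxy)-3-methoxybenzyl]-1,3-dithian-2-yl}-6-methoxyphenyl](4-(benzyloxy)-2-{2-[3-(benzyloxy)phenyl]ethyl}-6-methoxyphenyl)methanol (racemic), via lithiodithiane 13 (not isolated), via benzylated dithiane 14 (not isolated), via aryllithium 15 (not isolated)
Conditions: 3, n-BuLi (1.05 equiv), THF, −40 °C; 12 (1.0 equiv), −78 → 0 °C; n-BuLi (1.15 equiv), TMEDA, −10 → 0 °C; 11 (1.1 equiv), −78 → 0 °C; H2O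
Reagents that add atoms: none
Why: Corey–Seebach umpolung used as a linchpin: lithiodithiane 13, the masked acyl anion of aldehyde 2, displaces chloride from 12 (SN2) and so joins two carbons that are both electrophilic in their native state, the resulting 14 has no acidic dithiane C–H left so the second n-BuLi/TMEDA performs directed ortho-metalation at the only position flanked by OBn and OMe, and aryllithium 15 adds to the non-enolisable aldehyde 11 (1,2-addition); the carbinol stereocentre is formed as a racemate and is erased in step 6.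

Step 6
Reactants: 16 [2-(benzyloxy)-4-{2-[4-(benzyloxy)-3-methoxybenzyl]-1,3-dithian-2-yl}-6-methoxyphenyl](4-(benzyloxy)-2-{2-[3-(benzyloxy)phenyl]ethyl}-6-methoxyphenyl)methanol
Product: 17 4-{2-[3-hydroxy-4-({4-hydroxy-2-[2-(3-hydroxyphenyl)ethyl]-6-methoxyphenyl}methyl)-5-methoxyphenyl]ethyl}-2-methoxyphenol
Conditions: Raney Ni (W-2, large excess), H2 (1 atm), EtOH–THF, 60 °C
Reagents that add atoms: none
Why: Raney nickel under hydrogen effects Mozingo desulfurisation of the dithiane to CH2, hydrogenolysis of the four benzyl aryl ethers and hydrogenolysis of the doubly benzylic, electron-rich C–OH in one operation, leaving methyl ethers and arenes intact and giving the achiral target.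

**Compound list**

1 | 3-hydroxy-5-methoxybenzaldehyde | COc1cc(O)cc(C=O)c1 | starting material
2 | 3-(benzyloxy)-5-methoxybenzaldehyde | COc1cc(OCc2ccccc2)cc(C=O)c1 | intermediate
3 | 2-[3-(benzyloxy)-5-methoxyphenyl]-1,3-dithiane | COc1cc(OCc2ccccc2)cc(c1)C1SCCCS1 | intermediate
4 | 2,4-dihydroxy-6-methylbenzaldehyde (orcylaldehyde) | Cc1cc(O)cc(O)c1C=O | starting material
5 | 4-(benzyloxy)-2-hydroxy-6-methylbenzaldehyde | Cc1cc(OCc2ccccc2)cc(O)c1C=O | intermediate
6 | 4-(benzyloxy)-2-methoxy-6-methylbenzaldehyde | COc1cc(OCc2ccccc2)cc(C)c1C=O | intermediate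
7 | 1-(benzyloxy)-3-(bromomethyl)benzene | BrCc1cccc(OCc2ccccc2)c1 | starting material
8 | (E)-1-[4-(benzyloxy)-2-methoxy-6-methylphenyl]-N-tert-butylmethanimine | COc1cc(OCc2ccccc2)cc(C)c1/C=N/C(C)(C)C | intermediate
9 | benzylic lithio derivative of imine 8 | [Li]Cc1cc(OCc2ccccc2)cc(OC)c1/C=N/C(C)(C)C | intermediate
10 | (E)-1-[4-(benzyloxy)-2-{2-[3-(benzyloxy)phenyl]ethyl}-6-methoxyphenyl]-N-tert-butylmethanimine | COc1cc(OCc2ccccc2)cc(CCc2cccc(OCc3ccccc3)c2)c1/C=N/C(C)(C)C | intermediate
11 | 4-(benzyloxy)-2-{2-[3-(benzyloxy)phenyl]ethyl}-6-methoxybenzaldehyde | COc1cc(OCc2ccccc2)cc(CCc2cccc(OCc3ccccc3)c2)c1C=O | intermediate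
12 | 1-(benzyloxy)-4-(chloromethyl)-2-methoxybenzene | COc1cc(CCl)ccc1OCc1ccccc1 | starting material
13 | 2-lithio-2-[3-(benzyloxy)-5-methoxyphenyl]-1,3-dithiane | [Li]C1(SCCCS1)c1cc(OC)cc(OCc2ccccc2)c1 | intermediate
14 | 2-[3-(benzyloxy)-5-methoxyphenyl]-2-[4-(benzyloxy)-3-methoxybenzyl]-1,3-dithiane | COc1cc(OCc2ccccc2)cc(c1)C1(Cc2ccc(OCc3ccccc3)c(OC)c2)SCCCS1 | intermediate
15 | {2-(benzyloxy)-4-[2-(4-(benzyloxy)-3-methoxybenzyl)-1,3-dithian-2-yl]-6-methoxyphenyl}lithium | [Li]c1c(OC)cc(cc1OCc1ccccc1)C1(Cc2ccc(OCc3ccccc3)c(OC)c2)SCCCS1 | intermediate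
16 | [2-(benzyloxy)-4-{2-[4-(benzyloxy)-3-methoxybenzyl]-1,3-dithian-2-yl}-6-methoxyphenyl](4-(benzyloxy)-2-{2-[3-(benzyloxy)phenyl]ethyl}-6-methoxyphenyl)methanol, racemic | COc1cc(OCc2ccccc2)cc(CCc2cccc(OCc3ccccc3)c2)c1C(O)c1c(OC)cc(cc1OCc1ccccc1)C1(Cc2ccc(OCc3ccccc3)c(OC)c2)SCCCS1 | intermediate
17 | 4-{2-[3-hydroxy-4-({4-hydroxy-2-[2-(3-hydroxyphenyl)ethyl]-6-methoxyphenyl}methyl)-5-methoxyphenyl]ethyl}-2-methoxyphenol | COc1cc(CCc2cc(O)c(Cc3c(CCc4cccc(O)c4)cc(O)cc3OC)c(OC)c2)ccc1O | target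

**Step count**

Total steps: 6. Longest linear sequence: 4 steps (1 → 2 → 3 → 16 → 17, or equally 4 → 6 → 11 → 16 → 17).

**Three steps most likely to fail, with fallbacks**

Step 5 (one-flask alkylation, ortho-lithiation and addition). The second n-BuLi may attack the dithiane sulfur, or the crowded addition may stall in the salt-laden mixture. The fallback sets out from 3 (with 12) and returns at 17, removing sulfur before any aryl-lithium chemistry and ending without Raney nickel. The dithiane alkylation is run alone and 14 is isolated. Nickel boride (NiCl2·6H2O, NaBH4, MeOH–THF, 0 °C), which spares benzyl ethers, desulfurises 14 to 1-(benzyloxy)-3-{2-[4-(benzyloxy)-3-methoxyphenyl]ethyl}-5-methoxybenzene F1. This simple resorcinol diether is ortho-lithiated (n-BuLi, TMEDA, THF, 0 °C) and added to 11 to give the sulfur-free carbinol [2-(benzyloxy)-4-{2-[4-(benzyloxy)-3-methoxyphenyl]ethyl}-6-methoxyphenyl](4-(benzyloxy)-2-{2-[3-(benzyloxy)phenyl]ethyl}-6-methoxyphenyl)methanol F2. H2 over Pd/C (EtOAc–EtOH, trace HCl) then cleaves the four benzyl ethers and the benzylic C–OH to give 17.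

Step 4 (imine-directed lateral alkylation). Ring metalation between the two alkoxy groups, amide addition to the imine or sluggish benzylation could intervene. The fallback sets out from 6 and returns at 11, switching to o-toluate chemistry, the classical orsellinate alkylation. Pinnick oxidation (NaClO2, NaH2PO4, 2-methyl-2-butene) gives 4-(benzyloxy)-2-methoxy-6-methylbenzoic acid F3, and MeI/K2CO3 gives methyl 4-(benzyloxy)-2-methoxy-6-methylbenzoate F4. LDA (THF, −78 °C) followed by 7 gives methyl 4-(benzyloxy)-2-{2-[3-(benzyloxy)phenyl]ethyl}-6-methoxybenzoate F5. DIBAL-H reduces this to (4-(benzyloxy)-2-{2-[3-(benzyloxy)phenyl]ethyl}-6-methoxyphenyl)methanol F6, and MnO2 oxidises it to 11.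

Step 6 (global Raney nickel reduction). Debenzylation or carbinol hydrogenolysis may be incomplete, or a phenol ring may be partly saturated. The fallback sets out from 16 and returns at 17, separating the three reductions. Ionic deoxygenation (Et3SiH, TFA, CH2Cl2, 0 °C) of the carbinol gives 2-[3-(benzyloxy)-4-(4-(benzyloxy)-2-{2-[3-(benzyloxy)phenyl]ethyl}-6-methoxybenzyl)-5-methoxyphenyl]-2-[4-(benzyloxy)-3-methoxybenzyl]-1,3-dithiane F7. Nickel boride (NiCl2·6H2O, NaBH4) removes the dithiane to give 1-(benzyloxy)-2-(4-(benzyloxy)-2-{2-[3-(benzyloxy)phenyl]ethyl}-6-methoxybenzyl)-5-{2-[4-(benzyloxy)-3-methoxyphenyl]ethyl}-3-methoxybenzene F8. H2 over Pd(OH)2/C (EtOAc–MeOH) then removes the four benzyl groups to give 17.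

**Further compounds**

F1 | step 5 | 1-(benzyloxy)-3-{2-[4-(benzyloxy)-3-methoxyphenyl]ethyl}-5-methoxybenzene | COc1cc(OCc2ccccc2)cc(CCc2ccc(OCc3ccccc3)c(OC)c2)c1
F2 | step 5 | [2-(benzyloxy)-4-{2-[4-(benzyloxy)-3-methoxyphenyl]ethyl}-6-methoxyphenyl](4-(benzyloxy)-2-{2-[3-(benzyloxy)phenyl]ethyl}-6-methoxyphenyl)methanol | COc1cc(OCc2ccccc2)cc(CCc2cccc(OCc3ccccc3)c2)c1C(O)c1c(OC)cc(CCc2ccc(OCc3ccccc3)c(OC)c2)cc1OCc1ccccc1
F3 | step 4 | 4-(benzyloxy)-2-methoxy-6-methylbenzoic acid | COc1cc(OCc2ccccc2)cc(C)c1C(=O)O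
F4 | step 4 | methyl 4-(benzyloxy)-2-methoxy-6-methylbenzoate | COC(=O)c1c(C)cc(OCc2ccccc2)cc1OC
F5 | step 4 | methyl 4-(benzyloxy)-2-{2-[3-(benzyloxy)phenyl]ethyl}-6-methoxybenzoate | COC(=O)c1c(CCc2cccc(OCc3ccccc3)c2)cc(OCc2ccccc2)cc1OC
F6 | step 4 | (4-(benzyloxy)-2-{2-[3-(benzyloxy)phenyl]ethyl}-6-methoxyphenyl)methanol | OCc1c(CCc2cccc(OCc3ccccc3)c2)cc(OCc2ccccc2)cc1OC
F7 | step 6 | 2-[3-(benzyloxy)-4-(4-(benzyloxy)-2-{2-[3-(benzyloxy)phenyl]ethyl}-6-methoxybenzyl)-5-methoxyphenyl]-2-[4-(benzyloxy)-3-methoxybenzyl]-1,3-dithiane | COc1cc(OCc2ccccc2)cc(CCc2cccc(OCc3ccccc3)c2)c1Cc1c(OC)cc(cc1OCc1ccccc1)C1(Cc2ccc(OCc3ccccc3)c(OC)c2)SCCCS1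
F8 | step 6 | 1-(benzyloxy)-2-(4-(benzyloxy)-2-{2-[3-(benzyloxy)phenyl]ethyl}-6-methoxybenzyl)-5-{2-[4-(benzyloxy)-3-methoxyphenyl]ethyl}-3-methoxybenzene | COc1cc(OCc2ccccc2)cc(CCc2cccc(OCc3ccccc3)c2)c1Cc1c(OC)cc(CCc2ccc(OCc3ccccc3)c(OC)c2)cc1OCc1ccccc1
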